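(The runs are simulated for an exercise; noise was put on by code.)

Time first: epsilon stops at 5.0 min and theta at 8.0 min, so compare each flask at its own end.

common to all: substrate 20 mM
- green: partner 8.9 mM; run made earlier
- amber: partner 20 mM; run made earlier
- epsilon: partner 30.0 mM; time 5.0 min
- theta: partner 15.0 mM; time 8.0 min

- green (time / min: target / %, side product / %): 0.667: 3.5, 1.1; 1.33: 9.2, 0; 2.00: 15.5, 1.3; 2.50: 20.2, 0.8; 3.00: 22.5, 0.7; 4.00: 26.8, 0.6
- amber (time / min: target / %, side product / %): 0.250: 2.5, 0; 0.667: 7.7, 0; 1.33: 20.4, 0.1; 2.00: 31.5, 1.5; 2.50: 38.2, 0.6; 4.00: 53.9, 0.9

(standard deviation of a reading: 0.5 percentage points)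

- percentages count the substrate that a species holds: one side product counts as two

1. the flask that ends with the higher share of target in all that became target or side product, or "neither" when 2 percentage points or less lies between them (epsilon / theta / neither)
2. share of target in all that became target or side product, epsilon
3. share of target in all that became target or side product, theta

1. Read the side product. From 2.00 min on, neither earlier run shows a trend beyond the scatter, so average those 7 readings: 0.914%, give or take 0.19 percentage points. Call this reading the toll, the flat level of side product read from green and amber.

2. Apply the bench rule: the share of target, the selectivity, is target over target plus toll.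

3. Find the border. Divide the toll by the margin to get a target of 45.7%. Above it, a flask paying the toll stands within the margin of a perfect share, so two such flasks count as equal. Below it, the rule no longer promises "neither".

4. Place epsilon. It has more partner and more time than amber, so take amber's 53.9% at 4.00 min as a low estimate of its target. That is above the border, and with the toll it gives an estimated share of 98.3%.

5. Place theta. Interpolating on partner between green and amber gives 41.7% at 4.00 min. That is 4 points short of the border with 4.00 min left, and green gained 4.3 points in its last minute.

6. Commit: my reckoning says neither, with both shares near 98.0% or above.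

7. The forecast differs: epsilon, with 98% for epsilon and 95.5% for theta, on the ground that “Theta is starved”.

The flask gives neither: epsilon 98.2%, theta 98.7%.

    partner + intermediate A → target (k = 0.170 L mol⁻¹ s⁻¹)
    intermediate C → target (k = 0.0277 s⁻¹)
    substrate + intermediate C → side product (k = 3.18 L mol⁻¹ s⁻¹)
    intermediate A → intermediate B (k = 0.0590 s⁻¹)
    substrate → intermediate A (k = 0.117 s⁻¹)
    partner + intermediate B ⇌ intermediate C (K = 26.0 L mol⁻¹, k = 0.564 L mol⁻¹ s⁻¹)

Epsilon ends with 1.39% of side product and theta with 0.755%, so the level is not one number across these flasks. Put the toll on their final targets: 75.2% in epsilon gives 98.8%, and 58.2% in theta gives 98.5%. A neighbour of theta, charged with 25 mM of partner, ends with 80.6% of target; the toll gives 98.9%, and that neighbour stands at 98.5%.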